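**Plan**

- Labels: in the cyclobutane, Ca is the CH bonded to the indane CH2, Cb the CH on ring A (the benzene ring of the chromene), Cc the CH carrying catechol ring B, and Cd the CMe2 carbon. The retrosynthesis first removes the two silyl ethers, then cuts the ring A C6–CH2 bond of the indane (alkylborane/aryl bromide coupling) and the exocyclic carbon on Ca (methylenation of a ketone).
- Enabling feature: with Ca as a carbonyl carbon, the ring Ca–Cb–Cc–Cd is a ketene–alkene adduct. Cutting Ca–Cd and Cb–Cc (the trans-diaryl bond) gives a ring A arylacetamide as keteniminium precursor and the isobutenyl alkene of ring B.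
- Forward order of rings: the pyran ring on ring A (from phloroglucinol, carried as the saturated chroman), the cyclobutane by (2+2), the chromene double bond by dehydrogenation, and the five-membered indane ring last.
- Stereochemistry: Cc comes from the C2-symmetric pyrrolidine auxiliary in the (2+2); Cb equilibrates next to the carbonyl to the trans-diaryl isomer; Ca comes from hydroboration anti to ring A and is then held by the cis ring fusion.

Key step: step 9

Assumption: the (2R,5R) auxiliary is taken to induce the (2R,3R) cyclobutanone; should the sense prove opposite, the (2S,5S) amine is used in steps 5, 6 and 9 with no other change.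

**Route**

Step 1
Reactants: 1 phloroglucinol; 2 3,3-dimethylacrylic acid
Product: 3 5,7-dihydroxy-2,2-dimethylchroman-4-one
Conditions: P2O5/MeSO3H, 70 °C
Reagents that add atoms: none
Why: Friedel–Crafts acylation of the symmetric triol followed by intramolecular oxa-Michael addition of the neighbouring phenol should close the pyranone, and the symmetry of 1 rules out regioisomers.

Step 2
Reactants: 3 5,7-dihydroxy-2,2-dimethylchroman-4-one
Product: 4 5-hydroxy-7-methoxy-2,2-dimethylchroman-4-one
Conditions: MeI (1.05 equiv), K2CO3, acetone, rt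
Reagents that add atoms: iodomethane, CI
Why: Williamson etherification should take place only at the acidic 7-OH, because the 5-OH is tied up in a hydrogen bond to the C4 carbonyl.

Step 3
Reactants: 4 5-hydroxy-7-methoxy-2,2-dimethylchroman-4-one
Product: 5 7-methoxy-2,2-dimethylchroman-5-ol
Conditions: Zn(Hg), conc. HCl, MeOH, reflux
Reagents that add atoms: none
Why: Clemmensen reduction of the aryl ketone to CH2 is the classical way from chroman-4-ones to chromans, and the methyl ether and the pyran ring tolerate hot HCl.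

Step 4
Reactants: 5 7-methoxy-2,2-dimethylchroman-5-ol
Product: 6 7-methoxy-2,2-dimethylchroman-5-yl trifluoromethanesulfonate
Conditions: Tf2O, pyridine, CH2Cl2, 0 °C
Reagents that add atoms: trifluoromethanesulfonic anhydride, O=S(=O)(OS(=O)(=O)C(F)(F)F)C(F)(F)F
Why: O-sulfonylation of the phenol gives the aryl triflate that serves as the cross-coupling electrophile at C5.

Step 5
Reactants: 7 bromoacetyl bromide; 8 (2R,5R)-2,5-dimethylpyrrolidine
Product: 9 2-bromo-1-[(2R,5R)-2,5-dimethylpyrrolidin-1-yl]ethanone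
Conditions: Et3N, CH2Cl2, −78 → 0 °C
Reagents that add atoms: none
Why: N-acylation of the hindered secondary amine by the acyl bromide (Schotten–Baumann type) is far faster than N-alkylation by the α-bromide at low temperature, and the two stereocentres of the amine are untouched.

Step 6
Reactants: 9 2-bromo-1-[(2R,5R)-2,5-dimethylpyrrolidin-1-yl]ethanone; 6 7-methoxy-2,2-dimethylchroman-5-yl trifluoromethanesulfonate
Product: 11 1-[(2R,5R)-2,5-dimethylpyrrolidin-1-yl]-2-(7-methoxy-2,2-dimethylchroman-5-yl)ethanone, via bromozinc amide enolate 10 (not isolated)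
Conditions: Zn dust, THF, rt; then 6, Pd2(dba)3 (cat.), XPhos, THF, 65 °C
Reagents that add atoms: none
Why: zinc insertion gives the Reformatsky reagent, which should undergo Negishi-type α-arylation (oxidative addition of the triflate to zerovalent palladium, transmetalation, reductive elimination), and the neutral zinc enolate avoids diarylation.

Step 7
Reactants: 12 3,4-dihydroxybenzaldehyde
Product: 13 3,4-bis(tert-butyldimethylsilyloxy)benzaldehyde
Conditions: TBSCl, imidazole, DMF, rt
Reagents that add atoms: tert-butyldimethylsilyl chloride, CC(C)(C)[Si](C)(C)Cl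
Why: imidazole-promoted silylation of both phenols gives ethers that are inert to Tf2O, ylides, NBS and DDQ and are removed by fluoride at the end.

Step 8
Reactants: 13 3,4-bis(tert-butyldimethylsilyloxy)benzaldehyde
Product: 14 4-(2-methylprop-1-enyl)-1,2-bis(tert-butyldimethylsilyloxy)benzene
Conditions: i-PrPPh3I, n-BuLi, THF, 0 °C; then 13, 0 °C → rt
Reagents that add atoms: isopropyltriphenylphosphonium iodide, CC(C)[P+](c1ccccc1)(c1ccccc1)c1ccccc1.[I-]
Why: Wittig olefination of the aromatic aldehyde with the non-stabilised isopropylidene ylide gives the trisubstituted alkene, which has no geometric isomers.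

Step 9
Reactants: 11 1-[(2R,5R)-2,5-dimethylpyrrolidin-1-yl]-2-(7-methoxy-2,2-dimethylchroman-5-yl)ethanone; 14 4-(2-methylprop-1-enyl)-1,2-bis(tert-butyldimethylsilyloxy)benzene
Product: 17 (2R,3R)-3-[3,4-bis(tert-butyldimethylsilyloxy)phenyl]-2-(7-methoxy-2,2-dimethylchroman-5-yl)-4,4-dimethylcyclobutan-1-one, via keteniminium triflate 15 (not isolated), via cyclobutaniminium triflate 16 (not isolated)
Conditions: 14 (2 equiv), Tf2O, 2,4,6-collidine, CH2Cl2, −30 °C → reflux; then H2O, NaHCO3 (aq.), 40 °C
Reagents that add atoms: water, O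
Why: O-triflation of the amide and collidine-mediated loss of triflic acid should give the aryl keteniminium salt 15, whose central carbon is attacked by the CMe2 terminus of 14 (Ca–Cd), leaving a benzylic cation at Cc stabilised by the para silyloxy group of ring B. The enamine carbon Cb then collapses onto this cation (Cb–Cc), so the four-membered ring closes by a stepwise polar (2+2) cycloaddition (intermolecular addition, then cation–enamine ring closure) to give iminium 16, which water hydrolyses to 17 with release of the auxiliary. The closest known reaction type is the keteniminium–alkene (2+2) cycloaddition of tertiary amides activated by Tf2O, including amides of C2-symmetric 2,5-dimethylpyrrolidine. Cc is set in the ring-closing event under control of the pyrrolidinium methyl groups, which differentiate the two faces of the enamine, while Cb, next to the iminium and then the carbonyl carbon, equilibrates to the trans-diaryl arrangement. The step needs regioselectivity (benzylic rather than tertiary cation), which the electron-rich ring B secures, and chemoselectivity, which is secured by carrying ring A as the saturated chroman so that 14 is the only reactive alkene.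

Step 10
Reactants: 17 (2R,3R)-3-[3,4-bis(tert-butyldimethylsilyloxy)phenyl]-2-(7-methoxy-2,2-dimethylchroman-5-yl)-4,4-dimethylcyclobutan-1-one
Product: 18 (2R,3R)-2-(6-bromo-7-methoxy-2,2-dimethylchroman-5-yl)-3-[3,4-bis(tert-butyldimethylsilyloxy)phenyl]-4,4-dimethylcyclobutan-1-one
Conditions: NBS (1.05 equiv), MeCN, 0 °C, dark
Reagents that add atoms: N-bromosuccinimide, O=C1CCC(=O)N1Br
Why: electrophilic aromatic bromination should go to C6, which is para to the pyran oxygen and ortho to the methoxy group (the orientation shown by 3,5-dialkoxyalkylbenzenes, which brominate next to the alkyl group and not between the oxygens), while the silylated ring B is far less activated and the ketone is not enolised under neutral conditions.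

Step 11
Reactants: 18 (2R,3R)-2-(6-bromo-7-methoxy-2,2-dimethylchroman-5-yl)-3-[3,4-bis(tert-butyldimethylsilyloxy)phenyl]-4,4-dimethylcyclobutan-1-one
Product: 19 (2R,3R)-2-(6-bromo-7-methoxy-2,2-dimethyl-2H-chromen-5-yl)-3-[3,4-bis(tert-butyldimethylsilyloxy)phenyl]-4,4-dimethylcyclobutan-1-one
Conditions: DDQ, benzene, 80 °C
Reagents that add atoms: none
Why: DDQ dehydrogenation of a 2,2-dimethylchroman proceeds by hydride abstraction from C4, whose cation is stabilised by the para methoxy group and the ortho ring oxygen, followed by loss of a C3 proton; the other benzylic C–H bonds (Cb, meta to both oxygens and next to the carbonyl, and Cc on the cyclobutane) are not activated.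

Step 12
Reactants: 19 (2R,3R)-2-(6-bromo-7-methoxy-2,2-dimethyl-2H-chromen-5-yl)-3-[3,4-bis(tert-butyldimethylsilyloxy)phenyl]-4,4-dimethylcyclobutan-1-one
Product: 20 6-bromo-5-[(1S,2R)-2-[3,4-bis(tert-butyldimethylsilyloxy)phenyl]-3,3-dimethyl-4-methylidenecyclobutyl]-7-methoxy-2,2-dimethyl-2H-chromene
Conditions: Ph3PCH3Br, KOtBu, THF, 0 °C → rt
Reagents that add atoms: methyltriphenylphosphonium bromide, C[P+](c1ccccc1)(c1ccccc1)c1ccccc1.[Br-]
Why: Wittig methylenation is favoured by the strain-enhanced electrophilicity of the cyclobutanone, and any reversible enolisation at Cb returns the stable trans-diaryl isomer.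

Step 13
Reactants: 20 6-bromo-5-[(1S,2R)-2-[3,4-bis(tert-butyldimethylsilyloxy)phenyl]-3,3-dimethyl-4-methylidenecyclobutyl]-7-methoxy-2,2-dimethyl-2H-chromene
Product: 22 bis(tert-butyldimethylsilyl) ether of the target (Ca S; Cb R; Cc S), via B-alkyl-9-BBN borane 21 (not isolated)
Conditions: 9-BBN, THF, 0 °C → rt; then Pd(OAc)2 (cat.), SPhos, K3PO4 (aq.), THF, 50 °C
Reagents that add atoms: none
Why: 9-BBN should add to the exocyclic 1,1-disubstituted alkene (much faster than to the hindered cis-disubstituted chromene alkene) from the face anti to ring A on the neighbouring carbon, placing H trans and the CH2B arm cis to ring A and so setting Ca, after which an intramolecular B-alkyl Suzuki–Miyaura coupling with the C6 bromide closes the five-membered ring under mild phosphate conditions that the aryl silyl ethers should survive.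

Step 14
Reactants: 22 bis(tert-butyldimethylsilyl) ether of the target
Product: 23 CNP0207533.1 (target; Ca S; Cb R; Cc S)
Conditions: TBAF, AcOH, THF, 0 °C
Reagents that add atoms: none
Why: fluoride cleavage of the two aryl silyl ethers, buffered with acetic acid, should free the catechol without touching the chromene or any stereocentre.

**Compound list**

1 | phloroglucinol (benzene-1,3,5-triol) | Oc1cc(O)cc(O)c1 | starting material
2 | 3,3-dimethylacrylic acid (3-methylbut-2-enoic acid) | CC(C)=CC(=O)O | starting material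
3 | 5,7-dihydroxy-2,2-dimethylchroman-4-one | CC1(C)CC(=O)c2c(O)cc(O)cc2O1 | intermediate
4 | 5-hydroxy-7-methoxy-2,2-dimethylchroman-4-one | COc1cc(O)c2c(c1)OC(C)(C)CC2=O | intermediate
5 | 7-methoxy-2,2-dimethylchroman-5-ol | COc1cc(O)c2c(c1)OC(C)(C)CC2 | intermediate
6 | 7-methoxy-2,2-dimethylchroman-5-yl trifluoromethanesulfonate | COc1cc(OS(=O)(=O)C(F)(F)F)c2c(c1)OC(C)(C)CC2 | intermediate
7 | bromoacetyl bromide | BrCC(Br)=O | starting material
8 | (2R,5R)-2,5-dimethylpyrrolidine | C[C@@H]1CC[C@@H](C)N1 | starting material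
9 | 2-bromo-1-[(2R,5R)-2,5-dimethylpyrrolidin-1-yl]ethanone | BrCC(=O)N1[C@H](C)CC[C@H]1C | intermediate
10 | bromozinc enolate (Reformatsky reagent) of 9, not isolated | Br[Zn]CC(=O)N1[C@H](C)CC[C@H]1C | intermediate
11 | 1-[(2R,5R)-2,5-dimethylpyrrolidin-1-yl]-2-(7-methoxy-2,2-dimethylchroman-5-yl)ethanone | COc1cc2c(c(CC(=O)N3[C@H](C)CC[C@H]3C)c1)CCC(C)(C)O2 | intermediate
12 | 3,4-dihydroxybenzaldehyde | O=Cc1ccc(O)c(O)c1 | starting material
13 | 3,4-bis(tert-butyldimethylsilyloxy)benzaldehyde | O=Cc1ccc(O[Si](C)(C)C(C)(C)C)c(O[Si](C)(C)C(C)(C)C)c1 | intermediate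
14 | 4-(2-methylprop-1-enyl)-1,2-bis(tert-butyldimethylsilyloxy)benzene | CC(C)=Cc1ccc(O[Si](C)(C)C(C)(C)C)c(O[Si](C)(C)C(C)(C)C)c1 | intermediate
15 | (2R,5R)-1-[2-(7-methoxy-2,2-dimethylchroman-5-yl)ethenylidene]-2,5-dimethylpyrrolidinium triflate (keteniminium salt, not isolated) | COc1cc2c(c(C=C=[N+]3[C@H](C)CC[C@H]3C)c1)CCC(C)(C)O2.[O-]S(=O)(=O)C(F)(F)F | intermediate
16 | (2R,5R)-1-[(2R,3R)-3-[3,4-bis(tert-butyldimethylsilyloxy)phenyl]-2-(7-methoxy-2,2-dimethylchroman-5-yl)-4,4-dimethylcyclobutylidene]-2,5-dimethylpyrrolidinium triflate (not isolated) | COc1cc2c(c([C@H]3[C@H](c4ccc(O[Si](C)(C)C(C)(C)C)c(O[Si](C)(C)C(C)(C)C)c4)C(C)(C)C3=[N+]5[C@H](C)CC[C@H]5C)c1)CCC(C)(C)O2.[O-]S(=O)(=O)C(F)(F)F | intermediate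
17 | (2R,3R)-3-[3,4-bis(tert-butyldimethylsilyloxy)phenyl]-2-(7-methoxy-2,2-dimethylchroman-5-yl)-4,4-dimethylcyclobutan-1-one (aryl groups trans) | COc1cc2c(c([C@H]3[C@H](c4ccc(O[Si](C)(C)C(C)(C)C)c(O[Si](C)(C)C(C)(C)C)c4)C(C)(C)C3=O)c1)CCC(C)(C)O2 | intermediate
18 | (2R,3R)-2-(6-bromo-7-methoxy-2,2-dimethylchroman-5-yl)-3-[3,4-bis(tert-butyldimethylsilyloxy)phenyl]-4,4-dimethylcyclobutan-1-one | COc1cc2OC(C)(C)CCc2c([C@H]3[C@H](c4ccc(O[Si](C)(C)C(C)(C)C)c(O[Si](C)(C)C(C)(C)C)c4)C(C)(C)C3=O)c1Br | intermediate
19 | (2R,3R)-2-(6-bromo-7-methoxy-2,2-dimethyl-2H-chromen-5-yl)-3-[3,4-bis(tert-butyldimethylsilyloxy)phenyl]-4,4-dimethylcyclobutan-1-one | COc1cc2OC(C)(C)C=Cc2c([C@H]3[C@H](c4ccc(O[Si](C)(C)C(C)(C)C)c(O[Si](C)(C)C(C)(C)C)c4)C(C)(C)C3=O)c1Br | intermediate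
20 | 6-bromo-5-[(1S,2R)-2-[3,4-bis(tert-butyldimethylsilyloxy)phenyl]-3,3-dimethyl-4-methylidenecyclobutyl]-7-methoxy-2,2-dimethyl-2H-chromene (aryl groups trans) | COc1cc2OC(C)(C)C=Cc2c([C@H]3[C@H](c4ccc(O[Si](C)(C)C(C)(C)C)c(O[Si](C)(C)C(C)(C)C)c4)C(C)(C)C3=C)c1Br | intermediate
21 | 9-{[(1S,2R,3S)-2-(6-bromo-7-methoxy-2,2-dimethyl-2H-chromen-5-yl)-3-[3,4-bis(tert-butyldimethylsilyloxy)phenyl]-4,4-dimethylcyclobutyl]methyl}-9-borabicyclo[3.3.1]nonane (CH2B arm cis to ring A, not isolated) | COc1cc2OC(C)(C)C=Cc2c([C@H]3[C@H](c4ccc(O[Si](C)(C)C(C)(C)C)c(O[Si](C)(C)C(C)(C)C)c4)C(C)(C)[C@H]3CB5C6CCCC5CCC6)c1Br | intermediate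
22 | bis(tert-butyldimethylsilyl) ether of the target: 7-methoxy-2,2-dimethyl-2H-chromene whose C5 and C6 are joined through Cb(H)–Ca(H)–CH2 into a cis-fused indane, with the cyclobutane Ca–Cb–Cc–Cd carrying a 3,4-bis(tert-butyldimethylsilyloxy)phenyl group on Cc trans to ring A and two methyl groups on Cd; Ca S, Cb R, Cc S | COc1cc2c(c3c1C[C@H]1[C@@H]3[C@H](c3ccc(O[Si](C)(C)C(C)(C)C)c(O[Si](C)(C)C(C)(C)C)c3)C1(C)C)C=CC(C)(C)O2 | intermediate
23 | CNP0207533.1: the same ring system as 22 with a free 3,4-dihydroxyphenyl group on Cc; Ca S, Cb R, Cc S | COc1cc2c(c3c1C[C@H]1[C@@H]3[C@H](c3ccc(O)c(O)c3)C1(C)C)C=CC(C)(C)O2 | target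

**Step count and risks**

Total: 14 steps. Longest linear sequence: 11 steps (1, 2, 3, 4, 6, 9, 10, 11, 12, 13, 14).

Step 9. What may go wrong: bond formation through the wrong alkene terminus (tertiary instead of benzylic cation), acid-induced oligomerisation of the electron-rich styrene before it is captured, or weak facial discrimination by the auxiliary. The fallback sets out from 6, 8 and 13 and comes back to the route at 17 (through 16) by exchanging the roles of the two components. Aldehyde 13 is methylenated (Ph3PCH3Br, KOtBu, THF) to 4-ethenyl-1,2-bis(tert-butyldimethylsilyloxy)benzene F1. Heck coupling of triflate 6 with this styrene (Pd(OAc)2, PPh3, Et3N, LiCl, DMF, 90 °C) gives (E)-5-{2-[3,4-bis(tert-butyldimethylsilyloxy)phenyl]ethenyl}-7-methoxy-2,2-dimethylchroman F2. Amine 8 is acylated with isobutyryl chloride (Et3N, CH2Cl2) to 1-[(2R,5R)-2,5-dimethylpyrrolidin-1-yl]-2-methylpropan-1-one F3. Tf2O and collidine convert this amide into (2R,5R)-2,5-dimethyl-1-(2-methylprop-1-enylidene)pyrrolidinium triflate F4, a fully substituted and very electrophilic keteniminium salt. Its central carbon is attacked by the ring A carbon of the stilbene (Ca–Cb), because only ring B can stabilise the resulting benzylic cation, and the CMe2 carbon then closes onto it (Cd–Cc). This gives the same iminium 16 with the trans-diaryl geometry taken from the (E)-alkene, and hydrolysis gives 17.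

Step 13. What may go wrong: delivery of hydride to the face syn to ring A, which gives a boron-bearing arm that cannot reach C6, or slow oxidative addition at the doubly ortho-substituted bromide so that protodeboronation outruns ring closure. The fallback sets out from 20 and comes back at 22 by separating the two events and closing the ring without palladium. Hydroboration (9-BBN) followed by oxidation (NaOH, H2O2) gives the primary alcohol [2-(6-bromo-7-methoxy-2,2-dimethyl-2H-chromen-5-yl)-3-[3,4-bis(tert-butyldimethylsilyloxy)phenyl]-4,4-dimethylcyclobutyl]methanol F5, at which stage an unwanted Ca epimer could be removed. CBr4/PPh3 (Appel reaction) gives the corresponding (bromomethyl)cyclobutane F6. Bromine–lithium exchange at the aryl bromide (n-BuLi, THF, −100 °C) gives the C6 aryllithium F7, which on warming displaces the primary bromide (Parham cyclisation) to give 22.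

Step 10. What may go wrong: bromination at C8, between the two oxygens, once C6 is flanked by the bulky cyclobutyl group, or over-bromination. The fallback sets out from 11 and comes back at 18 by introducing the halogen before the cyclobutane exists. NBS in MeCN brominates 11, where only a CH2 group flanks C6, to give 2-(6-bromo-7-methoxy-2,2-dimethylchroman-5-yl)-1-[(2R,5R)-2,5-dimethylpyrrolidin-1-yl]ethanone F8. Tf2O and collidine convert it into the bromoaryl keteniminium triflate F9, which adds to alkene 14 as in step 9 to give the bromoaryl cyclobutaniminium triflate F10. Hydrolysis gives 18 directly, and step 10 is omitted.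

**Further compounds**

F1 | step 9 | 4-ethenyl-1,2-bis(tert-butyldimethylsilyloxy)benzene | C=Cc1ccc(O[Si](C)(C)C(C)(C)C)c(O[Si](C)(C)C(C)(C)C)c1
F2 | step 9 | (E)-5-{2-[3,4-bis(tert-butyldimethylsilyloxy)phenyl]ethenyl}-7-methoxy-2,2-dimethylchroman | COc1cc2c(c(/C=C/c3ccc(O[Si](C)(C)C(C)(C)C)c(O[Si](C)(C)C(C)(C)C)c3)c1)CCC(C)(C)O2
F3 | step 9 | 1-[(2R,5R)-2,5-dimethylpyrrolidin-1-yl]-2-methylpropan-1-one | CC(C)C(=O)N1[C@H](C)CC[C@H]1C
F4 | step 9 | (2R,5R)-2,5-dimethyl-1-(2-methylprop-1-enylidene)pyrrolidinium triflate | CC(C)=C=[N+]1[C@H](C)CC[C@H]1C.[O-]S(=O)(=O)C(F)(F)F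
F5 | step 13 | [2-(6-bromo-7-methoxy-2,2-dimethyl-2H-chromen-5-yl)-3-[3,4-bis(tert-butyldimethylsilyloxy)phenyl]-4,4-dimethylcyclobutyl]methanol (CH2OH cis to ring A) | COc1cc2OC(C)(C)C=Cc2c([C@H]3[C@H](c4ccc(O[Si](C)(C)C(C)(C)C)c(O[Si](C)(C)C(C)(C)C)c4)C(C)(C)[C@H]3CO)c1Br
F6 | step 13 | 6-bromo-5-[4-(bromomethyl)-2-[3,4-bis(tert-butyldimethylsilyloxy)phenyl]-3,3-dimethylcyclobutyl]-7-methoxy-2,2-dimethyl-2H-chromene | COc1cc2OC(C)(C)C=Cc2c([C@H]3[C@H](c4ccc(O[Si](C)(C)C(C)(C)C)c(O[Si](C)(C)C(C)(C)C)c4)C(C)(C)[C@H]3CBr)c1Br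
F7 | step 13 | C6 aryllithium derived from F6 (formed in the flask) | COc1cc2OC(C)(C)C=Cc2c([C@H]3[C@H](c4ccc(O[Si](C)(C)C(C)(C)C)c(O[Si](C)(C)C(C)(C)C)c4)C(C)(C)[C@H]3CBr)c1[Li]
F8 | step 10 | 2-(6-bromo-7-methoxy-2,2-dimethylchroman-5-yl)-1-[(2R,5R)-2,5-dimethylpyrrolidin-1-yl]ethanone | COc1cc2OC(C)(C)CCc2c(CC(=O)N3[C@H](C)CC[C@H]3C)c1Br
F9 | step 10 | (2R,5R)-1-[2-(6-bromo-7-methoxy-2,2-dimethylchroman-5-yl)ethenylidene]-2,5-dimethylpyrrolidinium triflate (formed in the flask) | COc1cc2OC(C)(C)CCc2c(C=C=[N+]3[C@H](C)CC[C@H]3C)c1Br.[O-]S(=O)(=O)C(F)(F)F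
F10 | step 10 | (2R,5R)-1-[(2R,3R)-2-(6-bromo-7-methoxy-2,2-dimethylchroman-5-yl)-3-[3,4-bis(tert-butyldimethylsilyloxy)phenyl]-4,4-dimethylcyclobutylidene]-2,5-dimethylpyrrolidinium triflate (formed in the flask) | COc1cc2OC(C)(C)CCc2c([C@H]3[C@H](c4ccc(O[Si](C)(C)C(C)(C)C)c(O[Si](C)(C)C(C)(C)C)c4)C(C)(C)C3=[N+]5[C@H](C)CC[C@H]5C)c1Br.[O-]S(=O)(=O)C(F)(F)F
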